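The runs are calculated with made-up constants; the scatter is artificial.

If your one reading of Q falls at 40 min, it is a point on a curve that may already have turned, and two of us disputed exactly that.

| setting | elm | larch | Sunday's | Monday's | Tuesday's |
|---|---|---|---|---|---|
| Z | 2.8 M | 2.8 M | 2.8 M | 2.8 M | 2.8 M |
| E | 12 mM | 110 mM | 16 mM | 48 mM | 140 mM |
| remark | run made earlier | run made earlier |  |  |  |
| time |  |  | 40 min | 40 min | 40 min |

| run | time / min | Q / % | Z / % |
|---|---|---|---|
| elm | 1.50 | 1.9 | 88.7 |
| elm | 4.00 | 4.8 | 72.9 |
| elm | 8.00 | 6.5 | 50.8 |
| elm | 20.0 | 9.5 | 20.6 |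
| larch | 2.50 | 17.9 | 63.4 |
| larch | 8.00 | 21.5 | 41.0 |
| larch | 12.0 | 18.4 | 32.7 |
| larch | 20.0 | 15.2 | 23.2 |

(readings scatter by 1 percentage point)

- percentages count the Z that a species holds: one X counts as two
- the earlier runs were read with a standard deviation of 1 percentage point
- candidate steps: Z -> G; 2 Z -> X; Z + E <-> Q + E; Q <-> J

1. which of the two there is more of at the end, Sunday's (G / Q)
2. which of the two there is more of at the end, Monday's (G / Q)
3. which of the two there is more of at the end, Tuesday's (G / Q)
4. amount of Q at the end, in percent of the Z charged, Sunday's
5. amount of Q at the end, in percent of the Z charged, Monday's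
6. amount of Q at the end, in percent of the Z charged, Tuesday's

The first chemist holds that Q accumulates. E carries Z into Q in a pseudo-first-order step, and elm's Q was still climbing at its last reading. She runs elm's last slope on to 40 min, scales it by Sunday's E over elm's, and gets 16.2% for Sunday's, with more E meaning more Q.

The second chemist, whose side I take, compares rates at one moment. E multiplies both the making of Q and its return to Z, so their ratio depends on Q over Z and not on E. Larch's Q reads highest at 8.00 min, where Q over Z reads 0.524. Below a ratio near that reading I expect Q to rise, and there the first view stands: elm's last reading gives 0.461. But Z keeps leaking to G, so the ratio drifts upward, to 0.655 in larch's last reading, and then Q returns to Z and drains with it.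

From then on I reckon with the pool half-life, the time in which Z and Q together fall by a factor of 2, read from larch's last two readings as 19.4 min.

With larch standing in for Tuesday's, the half-life carried on from larch's reading at 20.0 min gives me 7.44% of Q for Tuesday's, and 18.8% of Z and Q together. The other 81.2% lies in G, J and X, so I expect G to beat Q in Tuesday's unless J or X hold most of it. Sunday's and Monday's have E between elm's and larch's, and elm's Z and Q together read less than larch's at 20.0 min, so I expect G ahead of Q there too. For these two I estimate a range for Q: from 5.07%, elm's sum carried on with larch's half-life and shared at larch's peak ratio, up to elm's last reading of 9.5%.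

The forecast, also on the drain side, says G, G and G with Q at 8.6%, 9.3% and 8%, its Tuesday's Q higher than mine, holding that “high E only speeds the drain through Z to G”.

The flasks give G, G and G, with Q at 8.58%, 8.06% and 6.95%. Sunday's Q stands lower than her 16.2%, and Tuesday's Q lower than my 7.44%.

    Z → G (k = 0.00110 s⁻¹)
    2 Z → X (k = 1.10 × 10⁻⁶ M⁻¹ s⁻¹)
    Z + E ⇌ Q + E, rate k3*[Z]*[E] forward; the back reaction follows from the equilibrium constant (K = 0.510, k = 0.0240 M⁻¹ s⁻¹)
    Q ⇌ J (K = 0.330, k = 0.00430 s⁻¹)

The neighbour is Monday's flask read at 1.5 h, which is 50.0 min later. Over that time the pool half-life of 19.4 min, read in larch, gives Monday's Q a fall by a factor of 5.97, from 8.06% to 1.35%. The factor actually found is 5.13. That flask holds Q at 1.57%, with Z at 2.1% beside it and G at 95.6%.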